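## Retrosynthetic overview
1. C3=C4: ring-closing metathesis of a C4 acrylate with the prenyl terminus closes the oxepine bridge last. The C8 ester comes from a Mitsunobu inversion with a Sharpless-derived (2S,3R)-epoxy acid.
2. C13 and the metathesis methylene both come from one double Mannich reaction on the lactone/ester pair.
3. Key disconnection C5–C6: SmI2 turns the C6 aldehyde into a ketyl, which attacks C5, the β-carbon of a β-alkoxyacrylate hung on the tertiary C10–OH. This closes the oxepane and sets C5 and C6.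
4. C7–C8: auxiliary-controlled syn aldol of a succinate enolate. C10: Sharpless epoxidation of geraniol, carried on as (S)-linalool.
5. Ring order: oxepane, then γ-lactone, then oxepine.

Atom labels (germacrane numbering, used for all intermediates):
- C10 is the tertiary ether carbon (bearing methyl C14); C9 is CH2; C8 is the acyloxy carbon.
- C7 is the ring CH next to C8 that carries C11; C6 is the lactone O–CH; C5 is the ether O–CH.
- C4 is C(CO2Me) (ester carbon C15); C3 is =CH; C2 and C1 are CH2.
- C11, C12 and C13 are the lactone α-carbon, the lactone C=O and the exo-methylene.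
- Target configuration: 5R,6S,7R,8R,10S,2'S,3'R.

Assumption: (E)-2-methylbut-2-en-1-ol, mono-tert-butyl succinate and (4R)-4-benzyl-1,3-thiazolidine-2-thione are taken as catalogue chemicals, and C3=C4, which has no descriptor in the SMILES, has the only geometry a seven-membered ring allows.

## Route

Step 1
Reactants: 1 geraniol
Product: 2 (2S,3S)-2,3-epoxygeraniol
Conditions: Ti(OiPr)4 (5 mol%), L-(+)-diethyl tartrate (6 mol%), tBuOOH, 4 Å MS, CH2Cl2, −20 °C
Reagents that add atoms: tert-butyl hydroperoxide, CC(C)(C)OO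
Why: Katsuki–Sharpless asymmetric epoxidation; with the L-(+)-tartrate the E-allylic alcohol gives the (2S,3S)-epoxide (about 95% ee), and its tertiary C–O carbon is the future C10 (S).

Step 2
Reactants: 2 (2S,3S)-2,3-epoxygeraniol
Product: 4 (S)-linalool, via epoxy iodide 3 (not isolated)
Conditions: PPh3, I2, imidazole, THF, 0 °C; then Zn dust, EtOH, 50 °C
Reagents that add atoms: none
Why: Appel-type iodination followed by zinc-induced reductive fragmentation of the β-iodo epoxide (Boord-type elimination); the tertiary C–O bond is never broken, so C10 keeps its configuration.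

Step 3
Reactants: 4 (S)-linalool; 5 methyl propiolate
Product: 6 methyl (2E)-3-{[(3S)-3,7-dimethylocta-1,6-dien-3-yl]oxy}prop-2-enoate
Conditions: PMe3 (10 mol%), CH2Cl2, 0 °C to rt
Reagents that add atoms: none
Why: Phosphine-catalysed oxa-Michael addition to an ynoate, which also works for tertiary alcohols and gives the E-β-alkoxyacrylate, so the hindered C10–O–C5 ether is made without ionising C10.

Step 4
Reactants: 6 β-alkoxyacrylate
Product: 7 methyl (2E)-3-{[(3S)-3,7-dimethyl-1-oxooct-6-en-3-yl]oxy}prop-2-enoate (C8 aldehyde)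
Conditions: PdCl2(PhCN)2 (12 mol%), CuCl2·2H2O (12 mol%), AgNO2 (6 mol%), O2 (1 atm), tBuOH/MeNO2 15:1, rt
Reagents that add atoms: dioxygen, O=O
Why: Nitrite-modified aldehyde-selective Wacker oxidation; the quaternary, oxygen-bearing allylic carbon steers oxygen to the terminal carbon, the trisubstituted and push–pull alkenes are inert, and the neutral medium spares the elimination-prone β-oxy aldehyde.

Step 5
Reactants: 8 (4R)-4-benzyl-1,3-thiazolidine-2-thione; 9 4-tert-butoxy-4-oxobutanoic acid
Product: 10 tert-butyl 4-[(4R)-4-benzyl-2-thioxo-1,3-thiazolidin-3-yl]-4-oxobutanoate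
Conditions: DCC, 4-(dimethylamino)pyridine (10 mol%), CH2Cl2, 0 °C to rt
Reagents that add atoms: none
Why: Steglich-type N-acylation; the tert-butyl ester keeps C12 inert until step 10.

Step 6
Reactants: 7 C8 aldehyde; 10 N-succinyl thiazolidinethione
Product: 11 syn-aldol adduct (7R,8S,10S; free C8–OH, C6 as N-acyl thiazolidinethione, C12 as tert-butyl ester)
Conditions: 10, TiCl4 (1.05 equiv), iPr2NEt (1.1 equiv), N-methyl-2-pyrrolidinone (1 equiv), CH2Cl2, 0 °C; then 7, −78 to −20 °C
Reagents that add atoms: none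
Why: Crimmins-type titanium-enolate aldol in the Evans-syn manifold; the Z-enolate reacts through a non-chelated Zimmerman–Traxler chair on the face away from the benzyl group, setting C7 (R, as in the target) and C8 (S, corrected by inversion in step 15), while the amine is tied up as its hydrochloride so the aldehyde does not eliminate.

Step 7
Reactants: 11 syn-aldol adduct
Product: 12 C8 tert-butyldimethylsilyl ether of 11
Conditions: TBSOTf, 2,6-lutidine, CH2Cl2, −78 to −20 °C
Reagents that add atoms: tert-butyldimethylsilyl triflate, CC(C)(C)[Si](C)(C)OS(=O)(=O)C(F)(F)F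
Why: Silyl protection; it keeps the C8 oxygen out of the later lactonisation and blocks retro-aldol cleavage, and no stereocentre is touched.

Step 8
Reactants: 12 silyl ether
Product: 13 C6 aldehyde (7R,8S,10S)
Conditions: iBu2AlH (1.2 equiv), CH2Cl2, −78 °C; Rochelle salt
Reagents that add atoms: none
Why: Direct reductive cleavage of the N-acyl thiazolidinethione to the aldehyde; this activated amide is reduced far faster than the tert-butyl ester or the vinylogous carbonate, and the auxiliary is recovered.

Step 9 (key step)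
Reactants: 13 C6 aldehyde
Product: 14 oxepane hydroxy diester (C6–OH, C5–CH2CO2Me, C7–CH2CO2tBu, C8–OTBS; C5, C6, C7, C10 as in the target, C8 epimeric)
Conditions: SmI2 (3 equiv), MeOH (3 equiv), THF (5 mM), 0 °C
Reagents that add atoms: none
Why: Samarium diiodide ketyl–olefin reductive cyclisation (Nakata type): electron transfer turns the electrophilic aldehyde carbon C6 into a nucleophilic ketyl that adds 7-exo-trig to C5, the equally electrophilic β-carbon of the alkoxyacrylate, a second electron and MeOH deliver the ester, and in the chair-like transition state (trivalent samarium bridging the ketyl oxygen and the ester carbonyl, C7 and C8 substituents equatorial) the C6–OH ends up trans to both the C7 and C5 side chains, with the C5 arm cis to the homoprenyl arm on C10, which is the target arrangement.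

Step 10
Reactants: 14 oxepane hydroxy diester
Product: 15 trans-fused γ-lactone (C6–O–C12)
Conditions: SiO2, PhMe, reflux
Reagents that add atoms: none
Why: Silica-promoted cleavage of the tert-butyl ester with spontaneous lactonisation; only C12 becomes a free acid, so C6–OH closes on C12 and not on the C15 methyl ester, and no stereocentre is touched.

Step 11
Reactants: 15 γ-lactone
Product: 16 bis-Mannich base (CH2NMe2 on C11 and on C4; epimer mixture at these two centres, of no consequence)
Conditions: LDA (2.4 equiv), THF, −78 °C; Me2N=CH2+ I− (4 equiv), −78 to −40 °C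
Reagents that add atoms: N,N-dimethylmethyleneiminium iodide (Eschenmoser's salt), C=[N+](C)C.[I-]
Why: Double Mannich reaction of the lactone and ester lithium enolates; below −40 °C the β-alkoxy ester enolate is trapped faster than it can expel the ring oxygen, and the two amines serve as masked acrylates in steps 12 and 15.

Step 12
Reactants: 16 bis-Mannich base
Product: 17 C8 alcohol (8S)
Conditions: HF·pyridine, THF, 0 °C to rt; NaHCO3
Reagents that add atoms: none
Why: Fluoride desilylation; the lactone, ester, tertiary ether and amines are all stable to it.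

Step 13
Reactants: 18 (E)-2-methylbut-2-en-1-ol
Product: 19 [(2R,3R)-2,3-dimethyloxiran-2-yl]methanol
Conditions: Ti(OiPr)4 (5 mol%), D-(−)-diethyl tartrate (6 mol%), tBuOOH, 4 Å MS, CH2Cl2, −20 °C
Reagents that add atoms: tert-butyl hydroperoxide, CC(C)(C)OO
Why: Katsuki–Sharpless asymmetric epoxidation; the D-(−)-tartrate gives the (2R,3R)-epoxy alcohol, and the E-alkene fixes the trans relation of CH2OH and the C3 methyl.

Step 14
Reactants: 19 epoxy alcohol
Product: 20 (2S,3R)-2,3-dimethyloxirane-2-carboxylic acid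
Conditions: 2,2,6,6-tetramethylpiperidin-1-oxyl (10 mol%), PhI(OAc)2 (2.2 equiv), MeCN/H2O 1:1, rt
Reagents that add atoms: water, O
Why: Oxoammonium-catalysed oxidation of the primary alcohol to the acid; the epoxide geometry is unchanged and only the descriptor at C2 changes, for priority reasons.

Step 15
Reactants: 17 C8 alcohol; 20 epoxy acid
Product: 21 C8 (2S,3R)-epoxy ester (8R), still the bis-Mannich base
Conditions: PPh3, DIAD, 20 (3 equiv), PhMe, 0 °C to rt
Reagents that add atoms: none
Why: Mitsunobu esterification; SN2 attack of the carboxylate on the equatorial C8 oxyphosphonium ion inverts C8 from S to the target R, C7–H is not acidic so elimination is slow, and the masked acrylates cannot be attacked by PPh3.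

Step 16
Reactants: 21 epoxy ester
Product: 23 bis(methylene) ester (α-methylene lactone and C4 acrylate), via bis(methiodide) 22 (not isolated)
Conditions: MeI, CH2Cl2, rt; then aq NaHCO3, rt
Reagents that add atoms: none
Why: Exhaustive methylation and Hofmann-type E1cB elimination of both β-ammonium groups; the mild base spares the epoxy ester, and the stereorandom C11 and C4 centres disappear.

Step 17
Reactants: 23 bis(methylene) ester
Product: 24 target CNP0240298.1
Conditions: second-generation Hoveyda–Grubbs catalyst RuCl2(H2IMes)(=CH-C6H4-2-OiPr) (10 mol%), 1,4-benzoquinone (20 mol%), PhMe (1 mM), 80 °C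
Reagents that add atoms: none
Why: Ring-closing metathesis; ruthenium loads at the prenyl end (releasing isobutene) and closes on the C4 acrylate, because the seven-membered ring forms faster than the nine-membered ring through the lactone methylene, and the cis C5/C10 arms from step 9 allow the bridge.

## Compound list
1 | geraniol | CC(C)=CCC/C(C)=C/CO | starting material
2 | (2S,3S)-2,3-epoxygeraniol | CC(C)=CCC[C@]1(C)O[C@H]1CO | intermediate
3 | epoxy iodide (primary iodide of 2, same spatial arrangement) | CC(C)=CCC[C@]1(C)O[C@H]1CI | intermediate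
4 | (S)-linalool | CC(C)=CCC[C@](C=C)(C)O | intermediate
5 | methyl propiolate | C#CC(=O)OC | starting material
6 | methyl (2E)-3-{[(3S)-3,7-dimethylocta-1,6-dien-3-yl]oxy}prop-2-enoate | CC(C)=CCC[C@](C=C)(C)O/C=C/C(=O)OC | intermediate
7 | methyl (2E)-3-{[(3S)-3,7-dimethyl-1-oxooct-6-en-3-yl]oxy}prop-2-enoate | CC(C)=CCC[C@](CC=O)(C)O/C=C/C(=O)OC | intermediate
8 | (4R)-4-benzyl-1,3-thiazolidine-2-thione | S=C1N[C@H](Cc2ccccc2)CS1 | starting material
9 | 4-tert-butoxy-4-oxobutanoic acid | CC(C)(C)OC(=O)CCC(=O)O | starting material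
10 | tert-butyl 4-[(4R)-4-benzyl-2-thioxo-1,3-thiazolidin-3-yl]-4-oxobutanoate | CC(C)(C)OC(=O)CCC(=O)N1[C@H](Cc2ccccc2)CSC1=S | intermediate
11 | syn-aldol adduct (7R,8S,10S) | CC(C)=CCC[C@](C)(O/C=C/C(=O)OC)C[C@H](O)[C@@H](CC(=O)OC(C)(C)C)C(=O)N1[C@H](Cc2ccccc2)CSC1=S | intermediate
12 | C8 TBS ether of 11 | CC(C)=CCC[C@](C)(O/C=C/C(=O)OC)C[C@H](O[Si](C)(C)C(C)(C)C)[C@@H](CC(=O)OC(C)(C)C)C(=O)N1[C@H](Cc2ccccc2)CSC1=S | intermediate
13 | C6 aldehyde (7R,8S,10S) | CC(C)=CCC[C@](C)(O/C=C/C(=O)OC)C[C@H](O[Si](C)(C)C(C)(C)C)[C@@H](CC(=O)OC(C)(C)C)C=O | intermediate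
14 | oxepane hydroxy diester | O[C@H]1[C@H](CC(=O)OC(C)(C)C)[C@@H](O[Si](C)(C)C(C)(C)C)C[C@](C)(CCC=C(C)C)O[C@@H]1CC(=O)OC | intermediate
15 | trans-fused γ-lactone | C1C(=O)O[C@H]2[C@H]1[C@@H](O[Si](C)(C)C(C)(C)C)C[C@](C)(CCC=C(C)C)O[C@@H]2CC(=O)OC | intermediate
16 | bis-Mannich base, C8 OTBS | CN(C)CC1C(=O)O[C@H]2[C@H]1[C@@H](O[Si](C)(C)C(C)(C)C)C[C@](C)(CCC=C(C)C)O[C@@H]2C(CN(C)C)C(=O)OC | intermediate
17 | bis-Mannich base, C8 alcohol (8S) | CN(C)CC1C(=O)O[C@H]2[C@H]1[C@@H](O)C[C@](C)(CCC=C(C)C)O[C@@H]2C(CN(C)C)C(=O)OC | intermediate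
18 | (E)-2-methylbut-2-en-1-ol | C/C=C(\C)CO | starting material
19 | [(2R,3R)-2,3-dimethyloxiran-2-yl]methanol | OC[C@@]1(C)O[C@@H]1C | intermediate
20 | (2S,3R)-2,3-dimethyloxirane-2-carboxylic acid | OC(=O)[C@@]1(C)O[C@@H]1C | intermediate
21 | bis-Mannich base, C8 epoxy ester (8R) | CN(C)CC1C(=O)O[C@H]2[C@H]1[C@H](OC(=O)[C@@]1(C)O[C@@H]1C)C[C@](C)(CCC=C(C)C)O[C@@H]2C(CN(C)C)C(=O)OC | intermediate
22 | bis(methiodide) of 21 | C[N+](C)(C)CC1C(=O)O[C@H]2[C@H]1[C@H](OC(=O)[C@@]1(C)O[C@@H]1C)C[C@](C)(CCC=C(C)C)O[C@@H]2C(C[N+](C)(C)C)C(=O)OC.[I-].[I-] | intermediate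
23 | bis(methylene) ester (metathesis precursor) | C=C1C(=O)O[C@H]2[C@H]1[C@H](OC(=O)[C@@]1(C)O[C@@H]1C)C[C@](C)(CCC=C(C)C)O[C@@H]2C(=C)C(=O)OC | intermediate
24 | CNP0240298.1 | C=C1C(=O)O[C@H]2[C@H]1[C@H](OC(=O)[C@@]1(C)O[C@@H]1C)C[C@]1(C)CCC=C(C(=O)OC)[C@H]2O1 | target

## Step count and risks
Total steps: 17. Longest linear sequence: 14 (steps 1–4, 6–12, 15–17).

The three steps most likely to fail are 9, 15 and 17.

Step 9 could give pinacol dimers, plain reduction of the aldehyde, or the wrong C5/C6 pair. The fallback keeps the same bond but makes it with an acyl radical. Starting from 13, Pinnick oxidation (NaClO2, NaH2PO4, 2-methyl-2-butene) gives the carboxylic acid F1, and (PhSe)2/PBu3 converts it into the Se-phenyl selenoester F2. Treatment with (Me3Si)3SiH, Et3B and air closes the ring by 7-exo acyl-radical addition to the alkoxyacrylate and gives the oxepan-3-one F3, in which C5 can still equilibrate to the cis-2,7 arrangement. NaBH4 at −78 °C (axial attack, equatorial alcohol) then returns to 14.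

Step 15 could be sluggish or give the C8–C9 alkene. The fallback inverts C8 by redox chemistry and then acylates with retention. Starting from 17, Dess–Martin periodinane with NaHCO3 gives the C8 ketone F4, and LiBH(sBu)3 at −78 °C (equatorial attack) gives the axial 8R alcohol F5. Yamaguchi esterification with 20 (2,4,6-trichlorobenzoyl chloride, Et3N, 4-(dimethylamino)pyridine) returns to 21.

Step 17 could stall because ruthenium loads slowly on the trisubstituted alkene, or because the bridged ring is strained. The fallback swaps the olefin partner. Starting from 23, one equivalent of O3 at −78 °C with Me2S work-up cleaves only the electron-rich prenyl alkene and gives the C3 aldehyde F6. The Tebbe reagent Cp2Ti(μ-Cl)(μ-CH2)AlMe2 at −40 °C methylenates the aldehyde selectively to the terminal alkene F7, and this fast-initiating diene is closed with the same ruthenium carbene under ethene loss to reach 24.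

## Further compounds
F1 | step 9 | C6 carboxylic acid from 13 | CC(C)=CCC[C@](C)(O/C=C/C(=O)OC)C[C@H](O[Si](C)(C)C(C)(C)C)[C@@H](CC(=O)OC(C)(C)C)C(=O)O
F2 | step 9 | Se-phenyl selenoester of F1 | CC(C)=CCC[C@](C)(O/C=C/C(=O)OC)C[C@H](O[Si](C)(C)C(C)(C)C)[C@@H](CC(=O)OC(C)(C)C)C(=O)[Se]c1ccccc1
F3 | step 9 | oxepan-3-one (C6 ketone) | O=C1[C@H](CC(=O)OC(C)(C)C)[C@@H](O[Si](C)(C)C(C)(C)C)C[C@](C)(CCC=C(C)C)O[C@@H]1CC(=O)OC
F4 | step 15 | C8 ketone of the bis-Mannich base | CN(C)CC1C(=O)O[C@H]2[C@H]1C(=O)C[C@](C)(CCC=C(C)C)O[C@@H]2C(CN(C)C)C(=O)OC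
F5 | step 15 | 8R alcohol of the bis-Mannich base | CN(C)CC1C(=O)O[C@H]2[C@H]1[C@H](O)C[C@](C)(CCC=C(C)C)O[C@@H]2C(CN(C)C)C(=O)OC
F6 | step 17 | C3 aldehyde from 23 | C=C1C(=O)O[C@H]2[C@H]1[C@H](OC(=O)[C@@]1(C)O[C@@H]1C)C[C@](C)(CCC=O)O[C@@H]2C(=C)C(=O)OC
F7 | step 17 | terminal alkene | C=C1C(=O)O[C@H]2[C@H]1[C@H](OC(=O)[C@@]1(C)O[C@@H]1C)C[C@](C)(CCC=C)O[C@@H]2C(=C)C(=O)OC
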